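**Strategy.** Lobatin B is cut at C2–C3 of the 3(2H)-furanone (germacrane numbering). Its nine-membered oxacycle O–C3–C4=C5–C6–C7–C8–C9–C10 is read as the homologue of an eight-membered lactone in which the C3 carboxyl sits on the neighbouring 9-OH. In one operation base moves this acyl group to the adjacent tertiary C10 alkoxide (ring expansion by one atom), the C10 acetyl enolate condenses onto it, and acid dehydrates: furanone, ten-membered carbocycle and free 9-OH appear together. The precursor is a γ-lactone trans-fused to an eight-membered (Z)-2-methylenoate lactone bearing a 2-hydroxy-3-oxobutan-2-yl group on C9.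

Key step: step 16

Remark: germacrane numbering is used throughout (C1 ketone, C2=C3, C4=C5, C6 lactone carbinol, C7, C8 ester, C9 OH, C10 quaternary, C11–C13 methylene lactone); 2-C-methyl-D-erythrono-1,4-lactone (1) is taken as a catalogue compound, and the zinc Barbier step is assumed to follow the closed chair model (7,8-anti), which is why the isovalerate is introduced with inversion.

**Step 1**
Reactants: 1 2-C-methyl-D-erythrono-1,4-lactone [(3R,4R)-3,4-dihydroxy-3-methyloxolan-2-one]
Product: 2 (3aR,6aR)-2,2,3a-trimethyldihydrofuro[3,4-d][1,3]dioxol-4(3aH)-one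
Conditions: 2,2-dimethoxypropane, TsOH·H2O (cat.), acetone, rt
Reagents that add atoms: 2,2-dimethoxypropane COC(C)(C)OC
Why: Acid-catalysed transketalisation closes the cis-fused dioxolane on the cis-diol without touching either stereocentre (future C9 and C10).

**Step 2**
Reactants: 2 acetonide lactone
Product: 3 (3aR,6aR)-2,2,3a-trimethyltetrahydrofuro[3,4-d][1,3]dioxol-4-ol (anomer mixture)
Conditions: DIBAL-H (1.1 equiv), CH2Cl2, −78 °C; Rochelle salt
Reagents that add atoms: none
Why: Partial lactone reduction stops at the aluminium hemiacetal at −78 °C and gives the lactol.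

**Step 3**
Reactants: 3 lactol
Product: 4 [(4R,5S)-5-ethynyl-2,2,5-trimethyl-1,3-dioxolan-4-yl]methanol
Conditions: dimethyl (1-diazo-2-oxopropyl)phosphonate, K2CO3, MeOH, 0 °C → rt
Reagents that add atoms: Ohira–Bestmann reagent CC(=O)C(=[N+]=[N-])P(=O)(OC)OC
Why: Ohira–Bestmann (Seyferth–Gilbert) homologation acts on the open hydroxy-aldehyde tautomer, whose formyl group sits on the quaternary C10 and so cannot epimerise, and it frees the primary C8 hydroxyl at the same time.

**Step 4**
Reactants: 4 alkynol
Product: 5 (4S,5S)-5-ethynyl-2,2,5-trimethyl-1,3-dioxolane-4-carbaldehyde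
Conditions: Dess–Martin periodinane, CH2Cl2, 0 °C → rt (used crude)
Reagents that add atoms: none
Why: Dess–Martin oxidation of the primary alcohol under non-basic conditions should leave the α-alkoxy stereocentre C9 intact.

**Step 5**
Reactants: 6 (S)-but-3-ene-1,2-diol
Product: 7 (S)-1-[(tert-butyldiphenylsilyl)oxy]but-3-en-2-ol
Conditions: TBDPSCl (1.05 equiv), imidazole, CH2Cl2, 0 °C
Reagents that add atoms: tert-butyl(chloro)diphenylsilane CC(C)(C)[Si](Cl)(c1ccccc1)c1ccccc1
Why: The bulky silyl chloride silylates the primary hydroxyl of the 1,2-diol selectively.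

**Step 6**
Reactants: 7 silyl ether; 8 2-(bromomethyl)acrylic acid
Product: 9 (S)-1-[(tert-butyldiphenylsilyl)oxy]but-3-en-2-yl 2-(bromomethyl)acrylate
Conditions: DCC, DMAP (cat.), CH2Cl2, 0 °C
Reagents that add atoms: none
Why: Steglich esterification of the secondary allylic alcohol leaves the carbinol stereocentre (future C6) untouched.

**Step 7**
Reactants: 9 diene ester
Product: 10 (S)-3-(bromomethyl)-5-{[(tert-butyldiphenylsilyl)oxy]methyl}furan-2(5H)-one
Conditions: Grubbs II (5 mol %), toluene, 80 °C, 0.01 M
Reagents that add atoms: none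
Why: Ring-closing metathesis of the allyl acrylate-type diene gives the butenolide with loss of ethene, and the allylic bromide is tolerated by the ruthenium carbene.

**Step 8**
Reactants: 5 aldehyde; 10 bromomethyl butenolide
Product: 11 (4R,5S)-5-{[(tert-butyldiphenylsilyl)oxy]methyl}-4-{(R)-[(4R,5S)-5-ethynyl-2,2,5-trimethyl-1,3-dioxolan-4-yl](hydroxy)methyl}-3-methylideneoxolan-2-one (6,7-trans, 8R in target numbering)
Conditions: Zn dust, THF/sat. aq NH4Cl, 0 °C → rt
Reagents that add atoms: none
Why: In this Barbier allylation (SE2′) the E-locked allylzinc adds through its γ-carbon C7 in a Zimmerman–Traxler chair on the face anti to the CH2OTBDPS group (6,7-trans) with the aldehyde substituent equatorial (7,8-anti), which coincides with Felkin–Anh attack on the α-alkoxy aldehyde (8,9-anti) and should give the 8R carbinol and the exocyclic methylene.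

**Step 9**
Reactants: 11 Barbier adduct; 12 3-methylbutanoic (isovaleric) acid
Product: 13 (S)-[(2S,3S)-2-{[(tert-butyldiphenylsilyl)oxy]methyl}-4-methylidene-5-oxooxolan-3-yl][(4R,5S)-5-ethynyl-2,2,5-trimethyl-1,3-dioxolan-4-yl]methyl 3-methylbutanoate (8S)
Conditions: PPh3, DIAD (betaine preformed), toluene, 0 °C → rt
Reagents that add atoms: none
Why: Mitsunobu esterification displaces the alkoxyphosphonium by SN2, so the 8R carbinol is inverted to the required 8S isovalerate in the acylation step itself.

**Step 10**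
Reactants: 13 acetonide ester
Product: 14 (1S,2R,3S)-1-[(2S,3S)-2-{[(tert-butyldiphenylsilyl)oxy]methyl}-4-methylidene-5-oxooxolan-3-yl]-2,3-dihydroxy-3-methylpent-4-yn-1-yl 3-methylbutanoate (9-OH, 10-OH free)
Conditions: TFA/H2O (9:1), CH2Cl2, 0 °C
Reagents that add atoms: none
Why: Aqueous-acid hydrolysis removes the isopropylidene ketal, while the silyl ether, the esters and the tertiary propargylic alcohol should survive at 0 °C.

**Step 11**
Reactants: 14 diol; 15 2-(diethoxyphosphoryl)propanoic acid
Product: 16 the 9-O-[2-(diethoxyphosphoryl)propanoyl] ester of 14 (both epimers at the phosphorus-bearing carbon)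
Conditions: DCC, DMAP (cat.), CH2Cl2, 0 °C → rt
Reagents that add atoms: none
Why: Steglich esterification (via the phosphonoketene) acylates the secondary 9-OH while the tertiary propargylic 10-OH stays free, and the extra stereocentre is erased in step 14.

**Step 12**
Reactants: 16 silyl ether
Product: 17 the primary alcohol (16 with C5 as CH2OH)
Conditions: HF·pyridine, pyridine/THF, 0 °C → rt
Reagents that add atoms: none
Why: Buffered fluoride cleaves the primary silyl ether and avoids the acyl migrations that basic TBAF could trigger.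

**Step 13**
Reactants: 17 primary alcohol
Product: 18 the C5 aldehyde (lactone C6 bearing CHO)
Conditions: Dess–Martin periodinane, CH2Cl2, rt
Reagents that add atoms: none
Why: Dess–Martin oxidation takes the primary alcohol to the aldehyde, and the tertiary 10-OH cannot be oxidised.

**Step 14**
Reactants: 18 aldehyde phosphonate
Product: 19 the eight-membered lactone: α-methylene-γ-butyrolactone trans-fused at C6–C7 to the ring O9–C3(=O)–C4(CH3)=C5–C6–C7–C8–C9 (4Z), 8-O-isovaleryl, C9 bearing (S)-2-hydroxybut-3-yn-2-yl (6R,7S,8S,9R,10S)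
Conditions: LiCl, i-Pr2NEt, MeCN, 1 mM (slow addition), rt
Reagents that add atoms: none
Why: Intramolecular Horner–Wadsworth–Emmons olefination under Masamune–Roush conditions can only give the Z-alkene in an eight-membered ring, and the alkyne is kept until after this step because a methyl ketone would compete by six-membered olefination.

**Step 15**
Reactants: 19 alkynyl lactone
Product: 20 the same bicyclic dilactone with C9 bearing (R)-2-hydroxy-3-oxobutan-2-yl (6R,7S,8S,9R,10R)
Conditions: Hg(OTf)2 (5 mol %), H2O (3 equiv), MeCN, rt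
Reagents that add atoms: water O
Why: Mercury(II)-catalysed Markovnikov hydration (Kucherov type) of the tertiary ethynyl carbinol gives the α-hydroxy methyl ketone, and the electron-poor alkenes are inert.

**Step 16**
Reactants: 20 eight-membered lactone
Product: 24 lobatin B, via nine-membered lactone 21 (not isolated), via ring-opened diketone 22 (not isolated), via bridged hemiketal 23 (not isolated)
Conditions: LiHMDS (2.2 equiv), THF, −78 → −30 °C; then 1 M HCl, THF, 0 °C → rt
Reagents that add atoms: none
Why: LiHMDS forms the C10 alkoxide and the C2 enolate of the methyl ketone (C10 is quaternary, so there is no other enolisable side); the alkoxide adds to the neighbouring lactone carbonyl C3 through a five-membered orthoester-type intermediate and collapses to the nine-membered lactone 21, a 1,2-acyl shift that expands the ring by one atom and changes the ring oxygen from O9 to O10. The enolate then attacks C3 in a 5-exo-trig Claisen (Dieckmann-type) step that closes the furanone ring and, through the same C2–C3 bond, the ten-membered carbocycle. Collapse of that adduct to the diketone enolate 22 (also what a direct Baker–Venkataraman transfer from O9 through a six-membered transition state would give) is harmless, because on acidification the tertiary 10-OH re-adds to C3 (5-exo-trig, hemiketal 23) and water is lost to the conjugated vinylogous ester. The closest known reactions are the 1,2-acyl migration of diol monoesters, the Baker–Venkataraman transposition and the base-then-acid conversion of α-acyloxy ketones into 3(2H)-furanones. No stereocentre is created: C6–C10 are carried through, C10 cannot epimerise, and the 4Z geometry is fixed by the ring. The step needs the enolate to take the C3 acyl group and not the 8-O-isovalerate (five- or six-membered against seven-membered transition state), the isovalerate to stay on O8 (the neopentylic O9 is the poorer acyl acceptor; low temperature, 2.2 equiv of base, fast quench), and closure through O10 and not O9 (five- over six-membered hemiketal).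

**Compound list**

1 | 2-C-methyl-D-erythrono-1,4-lactone | C[C@@]1(O)[C@H](O)COC1=O | starting material
2 | (3aR,6aR)-2,2,3a-trimethyldihydrofuro[3,4-d][1,3]dioxol-4(3aH)-one | C[C@@]1(OC(C)(C)O2)[C@H]2COC1=O | intermediate
3 | (3aR,6aR)-2,2,3a-trimethyltetrahydrofuro[3,4-d][1,3]dioxol-4-ol | C[C@@]1(OC(C)(C)O2)[C@H]2COC1O | intermediate
4 | [(4R,5S)-5-ethynyl-2,2,5-trimethyl-1,3-dioxolan-4-yl]methanol | C[C@@](C#C)(OC(C)(C)O1)[C@H]1CO | intermediate
5 | (4S,5S)-5-ethynyl-2,2,5-trimethyl-1,3-dioxolane-4-carbaldehyde | C[C@@](C#C)(OC(C)(C)O1)[C@H]1C=O | intermediate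
6 | (S)-but-3-ene-1,2-diol | O[C@H](CO)C=C | starting material
7 | (S)-1-[(tert-butyldiphenylsilyl)oxy]but-3-en-2-ol | O[C@H](CO[Si](c1ccccc1)(c1ccccc1)C(C)(C)C)C=C | intermediate
8 | 2-(bromomethyl)acrylic acid | C=C(CBr)C(=O)O | starting material
9 | (S)-1-[(tert-butyldiphenylsilyl)oxy]but-3-en-2-yl 2-(bromomethyl)acrylate | C=C(CBr)C(=O)O[C@H](CO[Si](c1ccccc1)(c1ccccc1)C(C)(C)C)C=C | intermediate
10 | (S)-3-(bromomethyl)-5-{[(tert-butyldiphenylsilyl)oxy]methyl}furan-2(5H)-one | O=C1O[C@H](CO[Si](c2ccccc2)(c2ccccc2)C(C)(C)C)C=C1CBr | intermediate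
11 | Barbier adduct, 8R carbinol (name in step 8) | C=C1C(=O)O[C@H](CO[Si](c2ccccc2)(c2ccccc2)C(C)(C)C)[C@H]1[C@@H](O)[C@@H](OC(C)(C)O3)[C@]3(C)C#C | intermediate
12 | 3-methylbutanoic (isovaleric) acid | CC(C)CC(=O)O | starting material
13 | 8S isovalerate (name in step 9) | C=C1C(=O)O[C@H](CO[Si](c2ccccc2)(c2ccccc2)C(C)(C)C)[C@H]1[C@H](OC(=O)CC(C)C)[C@@H](OC(C)(C)O3)[C@]3(C)C#C | intermediate
14 | 9,10-diol (name in step 10) | C=C1C(=O)O[C@H](CO[Si](c2ccccc2)(c2ccccc2)C(C)(C)C)[C@H]1[C@H](OC(=O)CC(C)C)[C@@H](O)[C@@](C)(O)C#C | intermediate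
15 | 2-(diethoxyphosphoryl)propanoic acid | CCOP(=O)(OCC)C(C)C(=O)O | starting material
16 | 9-O-[2-(diethoxyphosphoryl)propanoyl] ester of 14 | C=C1C(=O)O[C@H](CO[Si](c2ccccc2)(c2ccccc2)C(C)(C)C)[C@H]1[C@H](OC(=O)CC(C)C)[C@@H](OC(=O)C(C)P(=O)(OCC)OCC)[C@@](C)(O)C#C | intermediate
17 | primary alcohol (C5 = CH2OH) | C=C1C(=O)O[C@H](CO)[C@H]1[C@H](OC(=O)CC(C)C)[C@@H](OC(=O)C(C)P(=O)(OCC)OCC)[C@@](C)(O)C#C | intermediate
18 | C5 aldehyde | C=C1C(=O)O[C@H](C=O)[C@H]1[C@H](OC(=O)CC(C)C)[C@@H](OC(=O)C(C)P(=O)(OCC)OCC)[C@@](C)(O)C#C | intermediate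
19 | eight-membered (4Z)-lactone on O9, C9 bearing (S)-2-hydroxybut-3-yn-2-yl | C=C1C(=O)O[C@@H]2/C=C(/C)C(=O)O[C@@H]([C@@](C)(O)C#C)[C@@H](OC(=O)CC(C)C)[C@@H]12 | intermediate
20 | eight-membered (4Z)-lactone on O9, C9 bearing (R)-2-hydroxy-3-oxobutan-2-yl | C=C1C(=O)O[C@@H]2/C=C(/C)C(=O)O[C@@H]([C@@](C)(O)C(C)=O)[C@@H](OC(=O)CC(C)C)[C@@H]12 | intermediate
21 | nine-membered lactone on O10 (C10 bearing CH3 and acetyl, free 9-OH) | C=C1C(=O)O[C@@H]2/C=C(/C)C(=O)O[C@@](C)(C(C)=O)[C@H](O)[C@@H](OC(=O)CC(C)C)[C@@H]12 | intermediate (not isolated)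
22 | ten-membered 1,3-diketone with 9-OH and 10-OH | C=C1C(=O)O[C@@H]2/C=C(/C)C(=O)CC(=O)[C@](C)(O)[C@H](O)[C@@H](OC(=O)CC(C)C)[C@@H]12 | intermediate (not isolated)
23 | bridged hemiketal (O10 added to C3) | C=C1C(=O)O[C@@H]2/C=C(/C)C3(O)CC(=O)[C@](C)(O3)[C@H](O)[C@@H](OC(=O)CC(C)C)[C@@H]12 | intermediate (not isolated)
24 | lobatin B | C=C1C(=O)O[C@@H]2/C=C(/C)C3=CC(=O)[C@](C)(O3)[C@H](O)[C@@H](OC(=O)CC(C)C)[C@@H]12 | target

**Step count.** 16 steps in total; the longest linear sequence is 13 steps (steps 1–4 and 8–16).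

**Steps most likely to fail**

1. Step 16. The lithium alkoxides may shuffle the two acyl groups among O8, O9 and O10, so that the isovalerate migrates or is itself taken by the enolate. The amide base may also attack or deprotonate the α-methylene lactone, and acid closure could run through O9 to a six-membered ring. Fallback, from 19 to 24: the terminal alkyne would be brominated (NBS, cat. AgNO3, acetone) to the bromoalkyne F1 and hydrated under gold catalysis (Ph3PAuNTf2, wet dioxane) to the α-bromomethyl ketone F2. SmI2 (2 equiv, THF, −78 °C) would then generate the samarium enolate by reductive C–Br cleavage, without amide base, for the same intramolecular acyl substitution; acidic work-up would close and dehydrate to 24.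

2. Step 14. Intermolecular olefination (dimers, oligomers) may outrun closure of the strained eight-membered ring, and the α-acyloxy aldehyde may epimerise at C6. Fallback, from 14 to 20: O9 would be acylated with methacrylic anhydride (DMAP) to the methacrylate F3, desilylated (HF·pyridine) to the alcohol F4 and oxidised (Dess–Martin) to the aldehyde F5. Takai–Lombardo methylenation (Zn, CH2Br2, TiCl4) would give the 6-vinyl lactone F6 and Hg(II)-catalysed hydration the methyl ketone F7. Ring-closing metathesis between vinyl and methacrylate (Grubbs II, toluene, 80 °C, high dilution) would then give 20.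

3. Step 9. The hindered alkoxyphosphonium may eliminate toward C7 or resist displacement by the weakly acidic isovaleric acid. Fallback, from 11 to 13: the carbinol would be converted into the triflate F8 (Tf2O, pyridine, CH2Cl2, −40 °C) and displaced with caesium 3-methylbutanoate/18-crown-6 in toluene (SN2, inversion) to give 13.

**Further compounds**

F1 | step 16 | bromoalkyne (19 with C≡C–Br) | C=C1C(=O)O[C@@H]2/C=C(/C)C(=O)O[C@@H]([C@@](C)(O)C#CBr)[C@@H](OC(=O)CC(C)C)[C@@H]12
F2 | step 16 | α-bromomethyl ketone (20 with C2 as CH2Br) | C=C1C(=O)O[C@@H]2/C=C(/C)C(=O)O[C@@H]([C@@](C)(O)C(=O)CBr)[C@@H](OC(=O)CC(C)C)[C@@H]12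
F3 | step 14 | 9-O-methacrylate of 14 | C=C1C(=O)O[C@H](CO[Si](c2ccccc2)(c2ccccc2)C(C)(C)C)[C@H]1[C@H](OC(=O)CC(C)C)[C@@H](OC(=O)C(C)=C)[C@@](C)(O)C#C
F4 | step 14 | desilylated primary alcohol | C=C1C(=O)O[C@H](CO)[C@H]1[C@H](OC(=O)CC(C)C)[C@@H](OC(=O)C(C)=C)[C@@](C)(O)C#C
F5 | step 14 | C5 aldehyde | C=C1C(=O)O[C@H](C=O)[C@H]1[C@H](OC(=O)CC(C)C)[C@@H](OC(=O)C(C)=C)[C@@](C)(O)C#C
F6 | step 14 | 6-vinyl lactone | C=C1C(=O)O[C@H](C=C)[C@H]1[C@H](OC(=O)CC(C)C)[C@@H](OC(=O)C(C)=C)[C@@](C)(O)C#C
F7 | step 14 | 6-vinyl lactone methyl ketone | C=C1C(=O)O[C@H](C=C)[C@H]1[C@H](OC(=O)CC(C)C)[C@@H](OC(=O)C(C)=C)[C@@](C)(O)C(C)=O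
F8 | step 9 | 8-O-triflate of 11 | C=C1C(=O)O[C@H](CO[Si](c2ccccc2)(c2ccccc2)C(C)(C)C)[C@H]1[C@@H](OS(=O)(=O)C(F)(F)F)[C@@H](OC(C)(C)O3)[C@]3(C)C#C
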